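Readings and results stem from a simulated flask for an exercise, noise included.

4 questions stand on the blue flask, and they are taken here as an oral, once the runs are laid out.

common to all: gas phase 74 mM (held)

|  | substrate | temperature | remark | time |
|---|---|---|---|---|
| blue | 2 M | 35 °C | the very flask that is asked about, followed so far |  |
| teal | 3 M | 30 °C | run made earlier |  |
| flask | 2.0 M | 35 °C |  | 2.0 d |

| run | time / h | target / % |
|---|---|---|
| blue | 2.50 | 12.5 |
| blue | 8.00 | 12.3 |
| blue | 15.0 | 13.8 |
| blue | 20.0 | 12.6 |
| blue | 30.0 | 10.9 |
| blue | 40.0 | 13.7 |
| blue | 50.0 | 14.2 |
| teal | 0.133 | 1.8 |
| teal | 0.417 | 4.0 |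
| teal | 0.667 | 6.1 |
| teal | 1.00 | 8.5 |
| teal | 1.50 | 8.4 |
| teal | 2.00 | 8.2 |
| teal | 2.50 | 9.3 |

(scatter of a reading: 1 percentage point)

- Monday's: at 2.0 d take out 90% of the target then present, then wait 15 h
- Thursday's: at 2.0 d raise the temperature by 25 K, then wait 15 h
- Saturday's: change nothing and wait 15 h more

- target, in percent of the substrate first charged, at 2.0 d
- what to do for the largest gain in target; "none" if nothing gains more than 2 percentage points (Monday's / Thursday's / Saturday's / none)
- target present, with what was taken out counted in, in percent of the substrate first charged, after Monday's
- target present, with what was taken out counted in, in percent of the substrate first charged, after Thursday's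

- what is taken out of target is counted as made
- what was read earlier has a scatter of 1 percentage point, one standard deviation
- at the start none of the gas phase is in solution

*What is in the blue flask at 2.0 d?* Its readings of target show no trend beyond their scatter over 1.30 decades of time, from 2.50 h to 50.0 h, so I take the mean of its 7 readings, 12.9%, as the answer for now, and I expect nothing from Saturday's.

*Does flat mean dead?* Not of itself: the gas phase is held and the blue readings leave 87.1% of the substrate unread, a remainder that may be inert or may stand in balance with target, which is thermodynamic control.

*What number carries that?* The gap L, the base-ten logarithm of unread remainder over target, which is 0.831 decades in the blue run and, from the last 4 teal readings with mean 8.60%, 1.03 decades in the teal run.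

*But the teal run also differs in substrate, and the two plateaus agree in concentration, 0.257 M and 0.258 M?* They do, so the slope of 0.0391 /K in decades, read between 30 °C and 35 °C, is a rough reading that mixes two settings, and I use what follows from it as a high estimate, assuming that the whole remainder exchanges. On that assumption I reckon 22.9% for Monday's, and for Thursday's a gap of −0.146 decades and so 58.3%. With an inert remainder, both stay at 12.9%. Thursday's high estimate stands higher than Monday's, so I answer Thursday's.

The forecast, which differs from my reckoning on what is best, gives 12.9% for now, none as best, and 12.9% and 12.9% for the two actions, on this ground: “If so, the reaction is dead.”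

The flask gives 13.0% and names Thursday's as best: Monday's reaches 21.7%, a gain of 8.7 percentage points, Thursday's reaches 33.4%, a gain of 20 points, and Saturday's gains 0 points.

    gas phase ⇌ dissolved gas, rate k1*(csat - [dissolved gas]) (kL = 0.410 /min)
    dissolved gas → decomposed reagent (k = 0.0150 /min, Ea = 99.0 kJ/mol)
    substrate → side product A (k = 0.00370 /min, Ea = 92.0 kJ/mol)
    substrate + dissolved gas → target (k = 0.130 /M/min, Ea = 76.0 kJ/mol)
    substrate + target → side product B (k = 0.00600 /M/min, Ea = 63.0 kJ/mol)
    target ⇌ isomer of the product (K = 2.90, k = 0.0530 /min, Ea = 90.0 kJ/mol, ΔH = −59.0 kJ/mol)
    (constants at 35 °C)

Both results lie lower than my high estimates. At 48.0 h the blue flask holds 37.7% as isomer of the product, 31.5% as side product A and 17.8% as side product B, so isomer over target stands at 0.462 decades, less than the gap of 0.831. Carried with the same slope to the neighbouring flask, the same flask run at 20 °C, the reckoned gap is 1.42 decades, which gives 3.66% of target, and at 48.0 h that flask holds 5.60% of target beside 52.7% of isomer of the product.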